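The plan cuts the γ-lactone from the cyclohexane at O–C8 and C11–C7. This ring is trans-fused (C11 on C7 β, O on C8 α, both equatorial) and O8 is cis to O9. Both bonds are therefore made by anti addition of oxygen and carbon across a C7=C8 cyclohexene. In one flask the free 9α-hydroxyl steers epoxidation to the α face, and an ethynylalane opens the oxirane at C7 from the β face. The precursor is a cyclohexene that already carries C5, C6, C9 and C10, three of them set by one catalytic enantioselective Diels–Alder reaction. Cyclocarbonylation of the ethynyl carbinol then closes the α-methylene lactone.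

Key step: step 8

Remark: elemane numbering is used (ring C5–C10; C14 methyl and C1=C2 vinyl on C10; C4 side chain on C5; C11–C13 on C7). β is the ring face of the C14 methyl and α the opposite face.
Assumption: the (S)-diphenylprolinol-derived oxazaborolidinium is taken to give the drawn enantiomer of 3; should the sense be opposite, its mirror-image catalyst is used.

Step 1
Reactants: 1 (E)-buta-1,3-dien-1-yl acetate; 2 ethyl (E)-3-methyl-4-oxobut-2-enoate
Product: 3 ethyl 5-acetoxy-6-formyl-6-methylcyclohex-3-ene-1-carboxylate (5β-CO2Et, 9α-OAc, 10α-CHO, 10β-CH3, C7=C8)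
Conditions: chiral oxazaborolidinium triflimide (from (S)-diphenylprolinol, o-tolylboronic acid, Tf2NH; 15 mol %), CH2Cl2, −78 → −40 °C
Reagents that add atoms: none
Why: Catalytic enantioselective Diels–Alder reaction in which the Lewis acid binds the formyl group, so C5 (β to CHO) should bond to the free diene terminus ("ortho" rule), CHO should lie endo (9-OAc cis to CHO), the E alkene keeps CHO and CO2Et trans, and the shielded catalyst face fixes the absolute sense of C5, C9 and C10 in one event.

Step 2
Reactants: 3 aldehyde ester
Product: 4 ethyl 5-acetoxy-6-methyl-6-vinylcyclohex-3-ene-1-carboxylate (configuration as in 3, 10α-vinyl)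
Conditions: Ph3PCH3Br, KHMDS, THF, −78 → 0 °C
Reagents that add atoms: methyltriphenylphosphonium bromide, C[P+](c1ccccc1)(c1ccccc1)c1ccccc1.[Br-]
Why: Wittig methylenation, in which the aldehyde has no α-hydrogen to epimerise and should react far faster with one equivalent of ylide than the acetate or the ethyl ester.

Step 3
Reactants: 4 vinyl ester
Product: 5 ethyl 5-acetoxy-6-methyl-2-oxo-6-vinylcyclohex-3-ene-1-carboxylate (C6 ketone conjugated with C7=C8)
Conditions: Rh2(cap)4 (1 mol %), t-BuOOH (5 equiv), K2CO3, CH2Cl2, rt
Reagents that add atoms: tert-butyl hydroperoxide, CC(C)(C)OO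
Why: Dirhodium caprolactamate/hydroperoxide allylic oxidation, in which C6H2 is the only free allylic methylene (the vinyl group has no allylic hydrogen and C9–H is hindered and acetoxylated), and the β-keto ester keeps the 5β-ester in its more stable equatorial place.

Step 4
Reactants: 5 enone
Product: 6 ethyl 5-acetoxy-2-hydroxy-6-methyl-6-vinylcyclohex-3-ene-1-carboxylate (6β-OH)
Conditions: NaBH4, CeCl3·7H2O, MeOH, −78 °C
Reagents that add atoms: none
Why: Luche 1,2-reduction, in which the axial C14 methyl stands 1,3 to C6 on the β face, so hydride should enter from the α face and set the 6β-carbinol.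

Step 5
Reactants: 6 hydroxy ester
Product: 7 5-methyl-6-[3-(trimethylsilyl)prop-1-en-2-yl]-5-vinylcyclohex-2-ene-1,4-diol (6β-OH, 9α-OH, 5β side chain)
Conditions: Me3SiCH2MgCl (8 equiv), CeCl3 (8 equiv), THF, −78 °C → rt; aq NH4Cl; SiO2, CH2Cl2
Reagents that add atoms: (trimethylsilyl)methylmagnesium chloride, C[Si](C)(C)C[Mg]Cl
Why: Cerium-mediated double addition to the ester followed by Peterson elimination (ester to allylsilane), where the weakly basic organocerium should spare the β-oxygenated C5–H from elimination and the same reagent takes off the 9-acetate.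

Step 6
Reactants: 7 allylsilane diol
Product: 8 5-methyl-6-(prop-1-en-2-yl)-5-vinylcyclohex-2-ene-1,4-diol (6β-OH, 9α-OH)
Conditions: TBAF·3H2O, THF, 60 °C
Reagents that add atoms: none
Why: Fluoride-induced protodesilylation of an allylsilane, in which protonation at either allyl terminus gives the same isopropenyl group and no stereocenter is touched.

Step 7
Reactants: 8 diol
Product: 9 6β-(tert-butyldimethylsilyl) ether of 8 (9α-OH free)
Conditions: TBSCl (1.05 equiv), imidazole, DMF, 0 °C
Reagents that add atoms: tert-butyldimethylsilyl chloride, CC(C)(C)[Si](C)(C)Cl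
Why: Selective silylation, since O9 is neopentyl (next to quaternary C10) and should react much more slowly than O6, which must stay blocked so that it can neither direct the epoxidation nor capture the acyl group later.

Step 8
Reactants: 9 silyl ether with free 9α-OH
Product: 11 7β-ethynyl-8α,9α-diol (6β-OTBS; vinyl and isopropenyl intact), via 7α,8α-epoxide 10 (not isolated)
Conditions: VO(acac)2 (3 mol %), t-BuOOH (1.05 equiv, decane), PhMe, 0 °C → rt; then Et2AlC≡CH (5 equiv), PhMe–hexane, −20 → 45 °C, same flask; aq Rochelle salt
Reagents that add atoms: tert-butyl hydroperoxide, CC(C)(C)OO; diethyl(ethynyl)aluminium, CC[Al](CC)C#C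
Why: The C9 hydroxyl binds the vanadium(V) tert-butylperoxide and hands oxygen to C7=C8 on its own α face, which makes O–C8 cis to O9, and the alane then activates the oxirane so that an ethynyl group enters C7 from the β face by SN2, which makes C7–C11 and leaves the oxygen on C8. The closest known reaction types are the hydroxyl-directed vanadium epoxidation of cyclohexenols and the alkynylalane opening of cyclohexene oxides to trans-2-ethynylcyclohexanols, here run in one flask. The only ring closed is the transient oxirane (concerted syn oxygen transfer), which is opened again in the same flask, and the lasting lactone ring follows in step 9. C8 is controlled by the C9 carbinol (directed delivery) and C7 by inversion at the oxirane carbon, so the net anti addition gives the 7β-C/8α-O pattern of a trans-fused lactone, which a suprafacial [3+2] addition to a cyclohexene cannot give. Chemoselectivity for the ring alkene over vinyl and isopropenyl rests on the allylic hydroxyl. Regioselectivity for C7 rests on the Fürst–Plattner rule in the half-chair with equatorial O6 and O9, where axial attack falls on C7, whereas attack at C8 would run 1,3-diaxial into the C14 methyl and the 6β-silyloxy group and lies next to the aluminium-bound O9.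

Step 9
Reactants: 11 ethynyl diol
Product: 12 6β-(tert-butyldimethylsilyloxy)-9α-hydroxyelema-1,3,11(13)-trien-12,8α-olide (trans-fused α-methylene-γ-lactone)
Conditions: PdCl2 (5 mol %), thiourea (10 mol %), CO (1 atm), acetone, 50 °C
Reagents that add atoms: carbon monoxide, [C-]#[O+]
Why: Palladium-catalysed cyclocarbonylation of a homopropargylic alcohol, in which the alkoxycarbonylpalladium unit on O8 should add 5-exo-dig to the alkyne and be protonated to C11=C13H2, while O9 (trans-1,3 to C11) cannot reach, O6 is silylated and no stereocenter changes.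

Step 10
Reactants: 12 hydroxy lactone; 13 angelic acid ((Z)-2-methylbut-2-enoic acid)
Product: 14 9α-angelate of 12
Conditions: 2,4,6-trichlorobenzoyl chloride, Et3N, PhMe, rt → 80 °C
Reagents that add atoms: none
Why: Yamaguchi esterification through the mixed anhydride, run without nucleophilic catalyst so that the Z geometry of the angelate should hold while the single free, hindered 9α-hydroxyl is acylated.

Step 11
Reactants: 14 angelate
Product: 15 6β-(tert-butyldimethylsilyloxy)-9α-angeloyloxy-15-oxoelema-1,3,11(13)-trien-12,8α-olide (2-substituted acrolein on C5)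
Conditions: SeO2 (1.5 equiv), 1,4-dioxane, 70 °C
Reagents that add atoms: selenium dioxide, O=[Se]=O
Why: Riley allylic oxidation (ene reaction, then [2,3]-shift), in which the isopropenyl group is the only electron-rich alkene with an allylic methyl, while the vinyl group has no allylic hydrogen and the lactone methylene and the angelate are electron-poor.

Step 12
Reactants: 15 silyl ether
Product: 16 target, 9α-angeloyloxy-6β-hydroxy-15-oxoelema-1,3,11(13)-trien-12,8α-olide
Conditions: HF·pyridine, THF, 0 °C → rt
Reagents that add atoms: none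
Why: Fluoride desilylation under mildly acidic conditions should free O6 without forming an alkoxide, so the acyl group should not migrate from O8 to the cis-disposed O6, and the enal, the angelate and the lactone should survive.

Compound list
1 | (E)-buta-1,3-dien-1-yl acetate | C=C/C=C/OC(C)=O | starting material
2 | ethyl (E)-3-methyl-4-oxobut-2-enoate | CCOC(=O)/C=C(\C)C=O | starting material
3 | ethyl 5-acetoxy-6-formyl-6-methylcyclohex-3-ene-1-carboxylate (5β-CO2Et, 9α-OAc, 10α-CHO) | O=C[C@]1(C)[C@H](OC(C)=O)C=CC[C@H]1C(=O)OCC | intermediate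
4 | ethyl 5-acetoxy-6-methyl-6-vinylcyclohex-3-ene-1-carboxylate | C=C[C@]1(C)[C@H](OC(C)=O)C=CC[C@H]1C(=O)OCC | intermediate
5 | ethyl 5-acetoxy-6-methyl-2-oxo-6-vinylcyclohex-3-ene-1-carboxylate | C=C[C@]1(C)[C@H](OC(C)=O)C=CC(=O)[C@H]1C(=O)OCC | intermediate
6 | ethyl 5-acetoxy-2-hydroxy-6-methyl-6-vinylcyclohex-3-ene-1-carboxylate (6β-OH) | C=C[C@]1(C)[C@H](OC(C)=O)C=C[C@@H](O)[C@H]1C(=O)OCC | intermediate
7 | 5-methyl-6-[3-(trimethylsilyl)prop-1-en-2-yl]-5-vinylcyclohex-2-ene-1,4-diol (6β,9α-diol) | C=C[C@]1(C)[C@H](O)C=C[C@@H](O)[C@H]1C(=C)C[Si](C)(C)C | intermediate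
8 | 5-methyl-6-(prop-1-en-2-yl)-5-vinylcyclohex-2-ene-1,4-diol (6β,9α-diol) | C=C[C@]1(C)[C@H](O)C=C[C@@H](O)[C@H]1C(C)=C | intermediate
9 | 6β-O-TBS ether of 8 | C=C[C@]1(C)[C@H](O)C=C[C@@H](O[Si](C)(C)C(C)(C)C)[C@H]1C(C)=C | intermediate
10 | 7α,8α-epoxide of 9 | C=C[C@]1(C)[C@H](O)[C@@H]2O[C@@H]2[C@@H](O[Si](C)(C)C(C)(C)C)[C@H]1C(C)=C | intermediate
11 | 7β-ethynyl-8α,9α-diol (6β-OTBS) | C=C[C@]1(C)[C@H](O)[C@H](O)[C@@H](C#C)[C@@H](O[Si](C)(C)C(C)(C)C)[C@H]1C(C)=C | intermediate
12 | 6β-TBSO-9α-hydroxyelema-1,3,11(13)-trien-12,8α-olide | C=C[C@]1(C)[C@H](O)[C@@H]2OC(=O)C(=C)[C@H]2[C@@H](O[Si](C)(C)C(C)(C)C)[C@H]1C(C)=C | intermediate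
13 | angelic acid | C/C=C(/C)C(=O)O | starting material
14 | 9α-angelate of 12 | C=C[C@]1(C)[C@H](OC(=O)/C(C)=C\C)[C@@H]2OC(=O)C(=C)[C@H]2[C@@H](O[Si](C)(C)C(C)(C)C)[C@H]1C(C)=C | intermediate
15 | 15-aldehyde of 14 | C=C[C@]1(C)[C@H](OC(=O)/C(C)=C\C)[C@@H]2OC(=O)C(=C)[C@H]2[C@@H](O[Si](C)(C)C(C)(C)C)[C@H]1C(=C)C=O | intermediate
16 | CNP0320538.1 | C=C[C@]1(C)[C@H](OC(=O)/C(C)=C\C)[C@@H]2OC(=O)C(=C)[C@H]2[C@@H](O)[C@H]1C(=C)C=O | target

Total step count: 12. Longest linear sequence: 12 steps (1 or 2 to 16).

Steps most likely to fail

Step 8. The oxirane is flanked by oxygenated carbons and by an axial side chain in the reactive half-chair. The alane stage may therefore stall, lose its preference for C7, or let the Lewis acid draw the nearby isopropenyl π bond into the opening. The fallback sets out from 9 and uses no Lewis acid and a different carbon unit. The epoxide 10 is isolated after the vanadium epoxidation and opened with dilithioacetate in DME at 55 °C to the 7β-carboxymethyl-8α,9α-diol F1. EDCI closes this to the trans-fused α-unsubstituted lactone F2. LDA (2.2 equiv) and dimethylmethyleneiminium iodide then give the α-(dimethylaminomethyl) lactone F3. Its methiodide F4 (MeI) loses the amine on NaHCO3, and the route is rejoined at 12.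

Step 4. Facial selectivity may be poor, because stereoelectronically preferred axial attack and the steric shield of the C14 methyl oppose each other. The fallback sets out from 5 and replaces facial control of hydride by an SN2 inversion. The reduction is run for the 6α-alcohol F5. A Mitsunobu reaction (AcOH, DIAD, PPh3) then inverts C6 to the 6β,9α-diacetate F6. Under the organocerium conditions of step 5, F6 loses both acetates as the ester is converted, and the route is rejoined at 7.

Step 11. The oxidation may stop at the allylic alcohol, run on to over-oxidised material, or attack the angelate methyl groups at the temperature needed. The fallback sets out from 14 and uses a photooxygenation. A Schenck ene reaction (O2, tetraphenylporphyrin, hν, CH2Cl2, 0 °C) at the only electron-rich alkene gives the 15-hydroperoxide F7. Ac2O/pyridine dehydrates it in a Kornblum–DeLaMare-type step, and the route is rejoined at 15.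

Further compounds
F1 | step 8 | 7β-carboxymethyl-8α,9α-diol (6β-OTBS) | C=C[C@]1(C)[C@H](O)[C@H](O)[C@@H](CC(=O)O)[C@@H](O[Si](C)(C)C(C)(C)C)[C@H]1C(C)=C
F2 | step 8 | trans-fused 8α,12-lactone without C13 (6β-OTBS, 9α-OH) | C=C[C@]1(C)[C@H](O)[C@@H]2OC(=O)C[C@H]2[C@@H](O[Si](C)(C)C(C)(C)C)[C@H]1C(C)=C
F3 | step 8 | α-(dimethylaminomethyl) lactone (C11 epimers) | C=C[C@]1(C)[C@H](O)[C@@H]2OC(=O)C(CN(C)C)[C@H]2[C@@H](O[Si](C)(C)C(C)(C)C)[C@H]1C(C)=C
F4 | step 8 | methiodide of F3 | C=C[C@]1(C)[C@H](O)[C@@H]2OC(=O)C(C[N+](C)(C)C)[C@H]2[C@@H](O[Si](C)(C)C(C)(C)C)[C@H]1C(C)=C.[I-]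
F5 | step 4 | 6α-epimer of 6 | C=C[C@]1(C)[C@H](OC(C)=O)C=C[C@H](O)[C@H]1C(=O)OCC
F6 | step 4 | 6β,9α-diacetate | C=C[C@]1(C)[C@H](OC(C)=O)C=C[C@@H](OC(C)=O)[C@H]1C(=O)OCC
F7 | step 11 | 15-hydroperoxide of 14 | C=C[C@]1(C)[C@H](OC(=O)/C(C)=C\C)[C@@H]2OC(=O)C(=C)[C@H]2[C@@H](O[Si](C)(C)C(C)(C)C)[C@H]1C(=C)COO
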